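(The data are simulated from invented constants.)

In the ochre flask, [G] plus the X and E converted stays at the charge of G, provided each turnover takes one G.

| flask | X | E | G | D | remark |
|---|---|---|---|---|---|
| ochre | 2 mM | 2 mM | 6 mM | 100 µM | the very flask that is asked about, followed so far |
| green | 1 mM | 1 mM | 6 mM | 100 µM | run made earlier |
| flask | 2.0 mM | 2.0 mM | 6.00 mM | 100 µM |  |

- ochre (time / s: Q / %, X / %): 10.0: 22.9, 27.3; 20.0: 34.3, 17.0; 30.0: 41.2, 10.3; 60.0: 47.5, 2.8; 120: 49.9, 0
- green (time / min: Q / %, X / %): 0.667: 45.0, 4.5; 1.33: 49.6, 0.6; 2.00: 50.0, 0.6; 3.00: 50.4, 0.4; 4.00: 50.3, 0

(standard deviation of a reading: 0.5 percentage points)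

* apparent order in D when 50 % of the X and E together are converted (percent change of the rate of making Q for one percent more D charged)
* apparent order in G when 50 % of the X and E together are converted (percent change of the rate of making Q for one percent more G charged)
* factor on the rate of making Q when 50 % of the X and E together are converted if G is charged twice over

- D is single-handed; X and E are mirror images of each other, charged as a racemate, each of them at the stated concentration
- no earlier run changes the charge of D; that part of a forecast is a guess
- no earlier run changes the charge of G; that part of a forecast is a guess

Q levels off near 50 % in both runs, with X read at 0 % and 0 % at the last readings, so Q comes from X. I read a decay constant for X of 0.0434 /s late in the ochre run and 0.0602 /s early in the green run. The ochre reading is lower, and the ochre run is charged with more X against the same G, though the two readings also differ in time. I take this, as a guess, as the first power of [G].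

The bench rule, pseudo-first-order in X, says that G, charged at 3.00 times X, stays constant, so the order in G is 1 and doubling G gives a factor of 2 on the rate. The balance tests that rule. At 50 % conversion in the ochre flask:

used G = 2.00 mM

[G] left = 4.00 mM

So the rule fails here, because a third of the charge is used. At fixed conversion, the rate goes as the charge minus the used G. This gives my carried quantity, the lever of G, which is the charge over what is left at that conversion:

lever = 1.50

Doubling the charge gives 2.50. The green charge has a lever of 1.20. The balance says nothing on D, since no run changes its charge.

The forecast gives 1.5 and 2.5 for G, as I do, and 1 for D, noting “The order in D is unmeasured”.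

The ochre flask gives 1.5 and 2.50 for G, beside my lever of 1.50, and 0.61 for D, with 63.6 % of the catalyst as Z at 50 % conversion.

    G + D + X → D + Q (k = 3.06 × 10⁵ /M²/s)
    G + D + E → D + L (k = 16800 /M²/s)
    2 D ⇌ Z, settled at all times (K = 24000 /M)

With [G], [X] and [E] as charged, the step to Q runs at 220 /min per D and the step to L at 12 /min, so X goes faster, by a selectivity factor of 18.3. At 5.00 min the ochre flask holds X 0 %, Q 50.0 %, L 24.0 % and E 26.0 %.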